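**Retrosynthetic overview**
- The lactone is reached by redox and acetal adjustments only from a 2‑alkenyl‑2,3‑dihydro‑4H‑pyran‑4‑one (methanol addition, axial‑selective ketone reduction, acetal hydrolysis, lactol oxidation).
- Key disconnection: the bond between the side‑chain alkene carbon and lactone C6, made by Rh(I)/(R)‑BINAP‑catalysed enantioselective dearomative 1,4‑alkenylation of 4H‑pyran‑4‑one with an (E)‑alkenylboronic acid.
- Enabling feature: the oxane ring O1–C2(=O)–C3–C4(OH)–C5–C6 carries oxygen at O1 and C4 exactly as γ‑pyrone does. C6 (α to the ring oxygen, allylic C–O) is the β‑carbon of the pyranone's vinylogous ester, and the enol ether left after addition (C2=C3) is a latent lactone carbonyl.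
- The boronic acid comes from a terminal alkyne whose anti‑1,3‑dimethoxy chain is built from cinnamaldehyde (Brown allylation, then reagent‑controlled propargylation).
- Ring order: the phenyl ring comes with cinnamaldehyde; the oxane ring is never closed but enters whole as flat 4H‑pyran‑4‑one and is dearomatised in the key step.

Key step: step 7

Remark on the chemistry: the target is read as the (4S,6R)‑lactone (4‑OH trans to the C6 side chain) with a (4R,6S)‑anti‑1,3‑dimethoxy chain. Boron reagents that transfer allyl or propargyl groups are treated as reagents and are not numbered.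

**Step 1**
Reactants: 1 (E)‑cinnamaldehyde
Product: 3 (3S,1E)‑1‑phenylhexa‑1,5‑dien‑3‑ol, via borinate ester 2 (not isolated)
Conditions: (−)‑Ipc2B(allyl) (commercial solution, from (+)‑α‑pinene), Et2O, −78 °C; then NaOH, H2O2, rt
Reagents that add atoms: (−)‑B‑allyldiisopinocampheylborane, C=CCB([C@@H]1C[C@@H]2C[C@@H](C2(C)C)[C@H]1C)[C@@H]1C[C@@H]2C[C@@H](C2(C)C)[C@H]1C
Why: Brown asymmetric allylboration through a closed chair transition state, in which this reagent delivers allyl to the Si face of the enal and so sets the (S)‑carbinol (the future styryl‑bearing methoxy centre).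

**Step 2**
Reactants: 3 (3S,1E)‑1‑phenylhexa‑1,5‑dien‑3‑ol
Product: 4 [(1E,3S)‑3‑methoxyhexa‑1,5‑dien‑1‑yl]benzene
Conditions: NaH, MeI, THF, 0 °C → rt
Reagents that add atoms: iodomethane, CI
Why: Williamson etherification of the sodium alkoxide, which is alkylated well below the temperature at which an anionic oxy‑Cope shift of this 1,5‑dien‑3‑olate would set in; no stereocentre is touched.

**Step 3**
Reactants: 4 [(1E,3S)‑3‑methoxyhexa‑1,5‑dien‑1‑yl]benzene
Product: 6 (3S,4E)‑3‑methoxy‑5‑phenylpent‑4‑enal, via diol 5 (not isolated)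
Conditions: OsO4 (2 mol%), NaIO4, 2,6‑lutidine, dioxane/H2O (3:1), 0 °C → rt; aldehyde used directly
Reagents that add atoms: osmium tetroxide, O=[Os](=O)(=O)=O (catalytic; source of the aldehyde oxygen, replenished by sodium periodate, [Na+].[O-]I(=O)(=O)=O)
Why: Lemieux–Johnson oxidation, in which OsO4 should dihydroxylate the unhindered monosubstituted alkene faster than the 1,2‑disubstituted styrenyl alkene that is flanked and inductively deactivated by the allylic methoxy group, and periodate cleaves the diol in situ.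

**Step 4**
Reactants: 6 (3S,4E)‑3‑methoxy‑5‑phenylpent‑4‑enal
Product: 8 (4R,6S,7E)‑6‑methoxy‑8‑phenyloct‑7‑en‑1‑yn‑4‑ol, via borate ester 7 (not isolated)
Conditions: allenylboronic acid pinacol ester, (R)‑TRIP phosphoric acid (10 mol%), 4 Å MS, toluene, −20 °C; aqueous work‑up
Reagents that add atoms: allenylboronic acid pinacol ester, C=C=CB1OC(C)(C)C(C)(C)O1
Why: Chiral phosphoric acid‑catalysed propargylboration (SE2′ through a six‑membered chair transition state), in which the (R)‑catalyst should direct attack to the Re face of the aldehyde and give the (4R)‑carbinol, a sense that coincides with the intrinsic 1,3‑anti preference of the β‑methoxy aldehyde (the antipodal catalyst is the remedy if the sense is reversed for this aldehyde).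

**Step 5**
Reactants: 8 (4R,6S,7E)‑6‑methoxy‑8‑phenyloct‑7‑en‑1‑yn‑4‑ol
Product: 9 (4R,6S,7E)‑4,6‑dimethoxy‑8‑phenyloct‑7‑en‑1‑yne
Conditions: NaH, MeI, THF, 0 °C
Reagents that add atoms: iodomethane, CI
Why: Williamson etherification, with NaH at 0 °C deprotonating the alcohol far faster than the alkyne C–H; no stereocentre is touched.

**Step 6**
Reactants: 9 (4R,6S,7E)‑4,6‑dimethoxy‑8‑phenyloct‑7‑en‑1‑yne
Product: 11 [(1E,4R,6S,7E)‑4,6‑dimethoxy‑8‑phenylocta‑1,7‑dien‑1‑yl]boronic acid, via catechol boronate 10 (not isolated)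
Conditions: catecholborane, THF, 70 °C; then H2O, rt
Reagents that add atoms: catecholborane, B1Oc2ccccc2O1; water, O
Why: Syn‑hydroboration of the terminal alkyne places boron on the terminal carbon and gives the (E)‑alkenylboronate, which water hydrolyses to the boronic acid, while the internal styrenyl alkene is inert at this temperature.

**Step 7**
Reactants: 11 [(1E,4R,6S,7E)‑4,6‑dimethoxy‑8‑phenylocta‑1,7‑dien‑1‑yl]boronic acid; 12 4H‑pyran‑4‑one (3 equiv)
Product: 13 (2R)‑2‑[(1E,4R,6S,7E)‑4,6‑dimethoxy‑8‑phenylocta‑1,7‑dien‑1‑yl]‑2,3‑dihydro‑4H‑pyran‑4‑one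
Conditions: [Rh(OH)((R)‑binap)]2 (3 mol% Rh), dioxane/H2O (10:1), 35 °C
Reagents that add atoms: none
Why: Proposed new method: transmetalation of 11 to the Rh(I)–OH complex should give an alkenyl–Rh(I) species that inserts one C=C bond of 12 with the alkenyl group going to the β‑carbon next to the ring oxygen, and water then protonates the oxa‑π‑allyl rhodium dienolate at carbon to release 13 and return Rh–OH; the closest known reaction types are the Rh(I)/BINAP‑catalysed 1,4‑addition of alkenylboronic acids to cyclic enones and of arylboron reagents to chromones and 4‑quinolones, whereas a monocyclic γ‑pyrone has not been used as acceptor. No ring is closed: the oxane ring of the target enters whole as the flat 6π pyranone and is dearomatised, and its C2v symmetry removes any question of regiochemistry. The one new stereocentre (C2 of 13, the future lactone C6) is set by the (R)‑BINAP–Rh complex, which discriminates the enantiotopic faces of the enone as it does for cyclohexenone (the sense is assigned by that analogy and would be corrected with the antipodal ligand), the stereocentres of 11 being too remote to interfere. Mono‑addition is needed and should be secured by the product being a vinylogous ester whose ring‑oxygen lone pair now feeds a single enone, helped by the excess of 12. Base‑free aqueous conditions at 35 °C are chosen so that the dienolate is protonated faster than it can lose the ring oxygen by β‑elimination or open as a 2H‑pyran, either of which would erase the new centre. Syn‑insertion leaves the (E)‑geometry of 11 untouched and the alkenyl–Rh species does not add to the ketone carbonyl.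

**Step 8**
Reactants: 13 (2R)‑2‑[(1E,4R,6S,7E)‑4,6‑dimethoxy‑8‑phenylocta‑1,7‑dien‑1‑yl]‑2,3‑dihydro‑4H‑pyran‑4‑one
Product: 14 (2R,6R)‑2‑[(1E,4R,6S,7E)‑4,6‑dimethoxy‑8‑phenylocta‑1,7‑dien‑1‑yl]‑6‑methoxyoxan‑4‑one
Conditions: CSA (5 mol%), MeOH, 0 °C → rt
Reagents that add atoms: methanol, CO
Why: Acid‑catalysed conjugate addition of methanol to the vinylogous ester via the ring oxocarbenium ion, where axial attack and the anomeric effect should give the 2,6‑trans acetal with axial OMe and equatorial alkenyl group.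

**Step 9**
Reactants: 14 (2R,6R)‑2‑[(1E,4R,6S,7E)‑4,6‑dimethoxy‑8‑phenylocta‑1,7‑dien‑1‑yl]‑6‑methoxyoxan‑4‑one
Product: 15 (2R,4S,6R)‑2‑[(1E,4R,6S,7E)‑4,6‑dimethoxy‑8‑phenylocta‑1,7‑dien‑1‑yl]‑6‑methoxyoxan‑4‑ol
Conditions: L‑Selectride, THF, −78 °C; then H2O
Reagents that add atoms: none
Why: Bulky‑hydride reduction of a chair oxanone, in which equatorial attack (the axial trajectory is blocked by the axial OMe) should give the axial alcohol cis to OMe and trans to the alkenyl group, which is the (4S) centre.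

**Step 10**
Reactants: 15 (2R,4S,6R)‑2‑[(1E,4R,6S,7E)‑4,6‑dimethoxy‑8‑phenylocta‑1,7‑dien‑1‑yl]‑6‑methoxyoxan‑4‑ol
Product: 16 (4S,6R)‑6‑[(1E,4R,6S,7E)‑4,6‑dimethoxy‑8‑phenylocta‑1,7‑dien‑1‑yl]oxane‑2,4‑diol (anomer mixture)
Conditions: AcOH/THF/H2O (3:1:1), 40 °C
Reagents that add atoms: water, O
Why: Hydrolysis of a 2‑deoxyglycoside‑type methyl acetal, which proceeds under acid mild enough to spare the allylic methyl ether, and only the anomeric centre is affected.

**Step 11**
Reactants: 16 (4S,6R)‑6‑[(1E,4R,6S,7E)‑4,6‑dimethoxy‑8‑phenylocta‑1,7‑dien‑1‑yl]oxane‑2,4‑diol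
Product: 17 (4S,6R)‑6‑[(1E,4R,6S,7E)‑4,6‑dimethoxy‑8‑phenylocta‑1,7‑dien‑1‑yl]‑4‑hydroxyoxan‑2‑one
Conditions: TEMPO (10 mol%), PhI(OAc)2, CH2Cl2, rt
Reagents that add atoms: none
Why: TEMPO/PhI(OAc)2 oxidation is selective for lactols over unactivated secondary alcohols, so both anomers should converge on the lactone with the axial C4–OH left free.

**Compound list**
1 | (E)‑cinnamaldehyde | O=C/C=C/c1ccccc1 | starting material
2 | (3S,1E)‑1‑phenylhexa‑1,5‑dien‑3‑yl diisopinocampheylborinate (not isolated) | C=CC[C@@H](/C=C/c1ccccc1)OB([C@@H]1C[C@@H]2C[C@@H](C2(C)C)[C@H]1C)[C@@H]1C[C@@H]2C[C@@H](C2(C)C)[C@H]1C | intermediate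
3 | (3S,1E)‑1‑phenylhexa‑1,5‑dien‑3‑ol | C=CC[C@@H](/C=C/c1ccccc1)O | intermediate
4 | [(1E,3S)‑3‑methoxyhexa‑1,5‑dien‑1‑yl]benzene | C=CC[C@@H](/C=C/c1ccccc1)OC | intermediate
5 | (4S,5E)‑4‑methoxy‑6‑phenylhex‑5‑ene‑1,2‑diol, both C2 epimers (not isolated) | OCC(O)C[C@@H](/C=C/c1ccccc1)OC | intermediate
6 | (3S,4E)‑3‑methoxy‑5‑phenylpent‑4‑enal | O=CC[C@@H](/C=C/c1ccccc1)OC | intermediate
7 | pinacol borate ester of 8 (not isolated) | C#CC[C@@H](OB1OC(C)(C)C(C)(C)O1)C[C@@H](/C=C/c1ccccc1)OC | intermediate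
8 | (4R,6S,7E)‑6‑methoxy‑8‑phenyloct‑7‑en‑1‑yn‑4‑ol | C#CC[C@@H](O)C[C@@H](/C=C/c1ccccc1)OC | intermediate
9 | (4R,6S,7E)‑4,6‑dimethoxy‑8‑phenyloct‑7‑en‑1‑yne | C#CC[C@@H](OC)C[C@@H](/C=C/c1ccccc1)OC | intermediate
10 | 2‑[(1E,4R,6S,7E)‑4,6‑dimethoxy‑8‑phenylocta‑1,7‑dien‑1‑yl]‑1,3,2‑benzodioxaborole (not isolated) | CO[C@H](C/C=C/B1Oc2ccccc2O1)C[C@@H](/C=C/c1ccccc1)OC | intermediate
11 | [(1E,4R,6S,7E)‑4,6‑dimethoxy‑8‑phenylocta‑1,7‑dien‑1‑yl]boronic acid | CO[C@H](C/C=C/B(O)O)C[C@@H](/C=C/c1ccccc1)OC | intermediate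
12 | 4H‑pyran‑4‑one | O=c1ccocc1 | starting material
13 | (2R)‑2‑[(1E,4R,6S,7E)‑4,6‑dimethoxy‑8‑phenylocta‑1,7‑dien‑1‑yl]‑2,3‑dihydro‑4H‑pyran‑4‑one | O=C1C[C@H](/C=C/C[C@@H](OC)C[C@@H](/C=C/c2ccccc2)OC)OC=C1 | intermediate
14 | (2R,6R)‑2‑[(1E,4R,6S,7E)‑4,6‑dimethoxy‑8‑phenylocta‑1,7‑dien‑1‑yl]‑6‑methoxyoxan‑4‑one | CO[C@H]1CC(=O)C[C@H](/C=C/C[C@@H](OC)C[C@@H](/C=C/c2ccccc2)OC)O1 | intermediate
15 | (2R,4S,6R)‑2‑[(1E,4R,6S,7E)‑4,6‑dimethoxy‑8‑phenylocta‑1,7‑dien‑1‑yl]‑6‑methoxyoxan‑4‑ol | CO[C@H]1C[C@@H](O)C[C@H](/C=C/C[C@@H](OC)C[C@@H](/C=C/c2ccccc2)OC)O1 | intermediate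
16 | (4S,6R)‑6‑[(1E,4R,6S,7E)‑4,6‑dimethoxy‑8‑phenylocta‑1,7‑dien‑1‑yl]oxane‑2,4‑diol (anomer mixture) | OC1C[C@@H](O)C[C@H](/C=C/C[C@@H](OC)C[C@@H](/C=C/c2ccccc2)OC)O1 | intermediate
17 | (4S,6R)‑6‑[(1E,4R,6S,7E)‑4,6‑dimethoxy‑8‑phenylocta‑1,7‑dien‑1‑yl]‑4‑hydroxyoxan‑2‑one | CO[C@H](C/C=C/[C@H]1C[C@H](O)CC(=O)O1)C[C@@H](/C=C/c1ccccc1)OC | target

**Totals**
Total step count: 11. Longest linear sequence: 11 steps (1 → 17); 4H‑pyran‑4‑one 12 enters at step 7.

**Three steps most likely to fail**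

Step 7 (proposed new method). Insertion of the electron‑rich, weakly aromatic pyranone C=C into the alkenyl–Rh bond may be slow, so that protodeboronation of 11 dominates. A second addition to 13 may compete. β‑Oxygen elimination or 2H‑pyran ring opening of the dienol(ate) before C‑protonation would erode the enantiomeric purity. The fallback forms the same bond with known chemistry and sets out from alkyne 9. Hydroboration with dicyclohexylborane, boron‑to‑zinc exchange with Me2Zn and amino‑alcohol (MIB)‑catalysed addition of the alkenylzinc (ligand enantiomer chosen for the (5R)‑carbinol) to the known aldehyde methyl (3S)‑3‑[(tert‑butyldimethylsilyl)oxy]‑5‑oxopentanoate F1 should give methyl (3S,5R,6E,9R,11S,12E)‑3‑[(tert‑butyldimethylsilyl)oxy]‑5‑hydroxy‑9,11‑dimethoxy‑13‑phenyltrideca‑6,12‑dienoate F2. PPTS in warm benzene should close this to the silyl‑protected lactone (4S,6R)‑4‑[(tert‑butyldimethylsilyl)oxy]‑6‑[(1E,4R,6S,7E)‑4,6‑dimethoxy‑8‑phenylocta‑1,7‑dien‑1‑yl]oxan‑2‑one F3, and HF·pyridine should remove the silyl group to give 17, where the fallback comes back to the route.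

Step 8. Under acid the β‑alkoxy ketone may open by retro‑oxa‑Michael elimination towards the conjugated dienone, with epimerisation or loss of the ring‑oxygen centre. The cinnamyl‑type methyl ether may also ionise and be transposed or scrambled in methanol. The fallback sets out from 13 and removes the ketone before any acid is used. Luche reduction (NaBH4, CeCl3, MeOH, −78 °C) should give the cis allylic alcohol (2R,4R)‑2‑[(1E,4R,6S,7E)‑4,6‑dimethoxy‑8‑phenylocta‑1,7‑dien‑1‑yl]‑3,4‑dihydro‑2H‑pyran‑4‑ol F4. PPh3·HBr‑catalysed addition of methanol to the enol ether (2‑deoxyglycoside formation from a glycal) should give (2R,4R,6R)‑2‑[(1E,4R,6S,7E)‑4,6‑dimethoxy‑8‑phenylocta‑1,7‑dien‑1‑yl]‑6‑methoxyoxan‑4‑ol F5. Buffered Dess–Martin oxidation of this equatorial alcohol returns to ketone 14, from which step 9 follows as planned.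

Step 3. Osmylation may not discriminate enough between the terminal and the styrenyl alkene, giving over‑cleavage to benzaldehyde‑type fragments. The β‑methoxy aldehyde may also lose methanol to the conjugated dienal during work‑up. The fallback sets out from 1 and avoids any alkene cleavage. A Ti(IV)/BINOL‑catalysed Mukaiyama aldol with the trimethylsilyl ketene S,O‑acetal of S‑tert‑butyl thioacetate (BINOL enantiomer chosen for the (S)‑adduct) should give the silyl ether S‑tert‑butyl (3S,4E)‑5‑phenyl‑3‑[(trimethylsilyl)oxy]pent‑4‑enethioate F6. Acidic work‑up desilylates it to S‑tert‑butyl (3S,4E)‑3‑hydroxy‑5‑phenylpent‑4‑enethioate F7. O‑Methylation with Me3OBF4 and proton sponge should give S‑tert‑butyl (3S,4E)‑3‑methoxy‑5‑phenylpent‑4‑enethioate F8, and DIBAL‑H at −78 °C reduces the thioester to aldehyde 6, where the route is rejoined.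

**Further compounds**
F1 | step 7 | methyl (3S)‑3‑[(tert‑butyldimethylsilyl)oxy]‑5‑oxopentanoate | COC(=O)C[C@@H](O[Si](C)(C)C(C)(C)C)CC=O
F2 | step 7 | methyl (3S,5R,6E,9R,11S,12E)‑3‑[(tert‑butyldimethylsilyl)oxy]‑5‑hydroxy‑9,11‑dimethoxy‑13‑phenyltrideca‑6,12‑dienoate | COC(=O)C[C@@H](O[Si](C)(C)C(C)(C)C)C[C@@H](O)/C=C/C[C@@H](OC)C[C@@H](/C=C/c1ccccc1)OC
F3 | step 7 | (4S,6R)‑4‑[(tert‑butyldimethylsilyl)oxy]‑6‑[(1E,4R,6S,7E)‑4,6‑dimethoxy‑8‑phenylocta‑1,7‑dien‑1‑yl]oxan‑2‑one | O=C1C[C@@H](O[Si](C)(C)C(C)(C)C)C[C@H](/C=C/C[C@@H](OC)C[C@@H](/C=C/c2ccccc2)OC)O1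
F4 | step 8 | (2R,4R)‑2‑[(1E,4R,6S,7E)‑4,6‑dimethoxy‑8‑phenylocta‑1,7‑dien‑1‑yl]‑3,4‑dihydro‑2H‑pyran‑4‑ol | C1=CO[C@@H](/C=C/C[C@@H](OC)C[C@@H](/C=C/c2ccccc2)OC)C[C@H]1O
F5 | step 8 | (2R,4R,6R)‑2‑[(1E,4R,6S,7E)‑4,6‑dimethoxy‑8‑phenylocta‑1,7‑dien‑1‑yl]‑6‑methoxyoxan‑4‑ol | CO[C@H]1C[C@H](O)C[C@H](/C=C/C[C@@H](OC)C[C@@H](/C=C/c2ccccc2)OC)O1
F6 | step 3 | S‑tert‑butyl (3S,4E)‑5‑phenyl‑3‑[(trimethylsilyl)oxy]pent‑4‑enethioate | CC(C)(C)SC(=O)C[C@@H](/C=C/c1ccccc1)O[Si](C)(C)C
F7 | step 3 | S‑tert‑butyl (3S,4E)‑3‑hydroxy‑5‑phenylpent‑4‑enethioate | CC(C)(C)SC(=O)C[C@@H](/C=C/c1ccccc1)O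
F8 | step 3 | S‑tert‑butyl (3S,4E)‑3‑methoxy‑5‑phenylpent‑4‑enethioate | CC(C)(C)SC(=O)C[C@@H](/C=C/c1ccccc1)OC
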